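## The problem

Compound 28 is a 6-oxabicyclo[3.2.2]nonane: a cycloheptenone (C1, C2, C3, C4, C5, C9, C8) whose C1 and C5 are spanned by a lactone bridge (C7=O, O6). C5 is therefore both the alkoxy carbon of the lactone and a methyl ketal, i.e. the pseudo-ester of a δ-keto acid. Of the four stereocenters, C1 (bridgehead between ketone and lactone carbonyl), C8 (aryl) and C9 (methyl) are contiguous, while C5 is not independent: once C1 is fixed, the bridge allows only one configuration there. In any open precursor C1 and C9 sit α to carbonyl groups and can epimerise, whereas C8 cannot, so C8 has to be set absolutely and its two neighbours placed trans to the aryl group on either side. The reagents are limited by the mixed ketal–lactone (lost to aqueous acid or base), the ene-1,4-dione pattern C2(=O)–C3=C4–C5 (a strong acceptor once the ketone is present), the terminal allyl double bond (no hydrogenation, no strong electrophiles, nothing that moves it into conjugation) and the electron-rich trimethoxyphenyl ring. The enabling feature is that C7(=O), O6 and C5, with C9H(CH3), C8H(Ar) and C1H, are the six ring atoms of a 2-methyl-3-arylglutaric anhydride in which one carbonyl carbon (C5) has taken up the enone carbon C4 and a methoxy group. The C4–C5 bond can therefore be made by adding an alkenyl metal, tethered to C1, to an anhydride carbonyl.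

## Retrosynthesis

**Adjustments at C2 and C5 (28 → 27 → 26).** No skeletal bond is cut first. The C2 ketone of 28 is taken back to the allylic alcohol 27, and the methyl ketal and free hydroxyl of 27 to the lactol silyl ether 26. Carrying C2 as a protected carbinol keeps the future bridgehead from being a β-dicarbonyl C–H in the open precursors, where it would quench an organometallic and epimerise freely. The forward steps need an acid-catalysed lactol-to-ketal exchange that gives the pseudo-ester and not the ring-opened ester, and an oxidation mild enough for the ketal.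

**Key cut, C4–C5 (26 → 23).** Cutting the bond between the enone CH and the lactol carbon turns the bicycle into the monocyclic anhydride 23. The neighbouring cuts are weaker: C1–C2 would need acylation of an anhydride enolate, C2–C3 leaves the seven-membered ring unmade, and opening the lactone C–O bond only exposes a keto acid with the carbocycle intact. The chosen cut removes the carbocycle, the bridge and the quaternary stereocenter together, and both carbonyl carbons of 23 are already at the right oxidation level. The forward reaction is an intramolecular alkenylchromium addition to one anhydride carbonyl, which has no direct precedent. It requires a Z alkenyl iodide, a tether anchored on the ring carbon next to the other carbonyl, and a protected carbinol.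

**Unmasking the anhydride (23 → 22 → 21).** The anhydride C–O bond is cut to diacid 22, whose two carboxyl groups are traced to an acyl oxazolidinone and a tert-butyl thioester in 21. Two different acyl derivatives are preferred to two esters because a single cold peroxide-assisted hydrolysis frees both, without the hot hydroxide that would threaten the β-silyloxy acid and the α-stereocenters. The silyl ether is traced to aldol 20.

**C3–C1' aldol cut (20 → 12 + 17).** The bond between the future bridgehead and the carbinol carbon is cut to imide 12 and iodo-enal 17. Cutting the carbinol–alkene bond instead would need a 2-metallated 1-iodoalkene, which is not a workable reagent. The aldol cut also settles which α-carbon of the glutarate reacts, because only the imide arm is enolised, and it puts the bridgehead configuration under auxiliary control rather than under the weak bias of the neighbouring aryl-bearing carbon. The forward reaction must be a syn-selective auxiliary-controlled aldol on a hindered enolate with a sensitive β-iodo enal.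

**Iodo-enal (17 → 16 → 13 + 14).** The allyl–C2 bond and the C–I bond are cut together: anti-allylmagnesiation of alkynol 13 with Grignard reagent 14, then iodinolysis, gives iodo alcohol 16 with iodine cis to the CH2OH carbon. That is the geometry the ring closure needs, and oxidation then gives 17. This is shorter than any olefination route to a trisubstituted Z iodide.

**Imide (12 → 9 + 10; 9 → 8 → 7).** The N-acyl bond is cut to acid 9 and oxazolidinone 10. Acid 9 goes back through methyl ester 8 to malonate 7 by demethylation and dealkoxycarbonylation. The malonate is kept to this point because it is the chelating group the asymmetric step needs, and the thioester on the other arm survives both unmasking steps.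

**C(aryl)–C(methyl) Michael cut (7 → 3 + 6).** The bond between the aryl-bearing and methyl-bearing carbons is cut to arylidene malonate 3 and silyl ketene acetal 6. Cutting the aryl–carbon bond (conjugate arylation) would leave the methyl center to an uncontrolled protonation. Cutting here creates both stereocenters in one catalytic step from achiral partners. The forward reaction needs face selectivity on 3 from a chiral Lewis acid and simple diastereoselection from the geometry of 6.

**Starting materials (3 → 1 + 2; 6 → 4).** The C=C bond of 3 is cut to aldehyde 1 and malonate 2 (Knoevenagel condensation). Ketene acetal 6 comes from thioester 4 through its lithium enolate 5.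

## Roads not taken

Alternative 1: The two bonds that join the three-carbon bridge to the rest of the carbocycle (C1–C2 and C4–C5) are cut together. In the forward sense pyrone A2 and cyclopropenone ketal A3 combine thermally in a [4+3] cycloaddition across pyrone C3 and C6, and the adduct expels the pyrone O–C(=O) bridge to give tropone ketal A1. The merit is speed: the seven-membered ring, the masked C2 ketone, the enol ether at the future ketal carbon, the methyl group and the carboxyl are assembled in one step from two achiral pieces. The weak points lie in what A1 lacks. It has no stereocenter, and the aryl group must be added to a cross-conjugated trienoate where 1,4-, 1,6- and 1,8-addition compete. The aryl/methyl relationship would then rest on protonation of a dienolate, the allyl group has to be placed on an unactivated vinylic carbon, and the absolute configuration needs an enantioselective arylation of an unusual acceptor. Alternative 1 reaches the ring much sooner than the chosen plan. Against that, the chosen plan sets aryl, methyl and allyl before the ring exists and fixes every stereocenter by reagent control.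

Alternative 2: The aryl–C8 bond and the C1–C2 bond are cut. In the forward sense aryl Grignard A6 adds under copper mediation to the chiral-pool lactone A5 anti to its methyl group, and the lactone enolate is trapped by iodo-enal 17 to give lactone aldol A4. This relays three stereocenters in one flask, is convergent, shares fragment 17 with the chosen plan, and its later ring closure could be an ordinary alkenyl iodide–aldehyde closure with solid precedent. In those respects it is better than the chosen plan, which needs six steps to reach the same stereotriad and closes its ring by an untested addition. Its weakness is the oxidation level. The future ketal carbon of A4 is a CH2–O, two levels too low, so the lactone must be opened (the hydroxy acid tends to re-close), protected and oxidised after the sensitive aldol is in place. The magnesium or copper enolate aldol also gives little control at the carbinol and can revert. The chosen plan sets against this that both carbonyl carbons are at the final oxidation level from the start, that the bridgehead and carbinol are auxiliary-controlled, and that the closure delivers the pseudo-acid directly.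

Alternative 3: Both ring bonds of the aryl-bearing carbon (C1–C8 and C8–C9) are cut. In the forward sense aldehyde 1 condenses with the β-keto ester CH2 of enedione A8, and the ethyl-ketone α-carbon then adds to the arylidene in a 7-endo-trig Michael closure to give cycloheptenedione ester A7. Ester cleavage, lactolisation and ketalisation would finish the synthesis in very few steps, and the two centers next to the aryl carbon in A7 are epimerisable, so the relative configuration can settle thermodynamically. In step economy this road is clearly better than the chosen plan. Its weak points are the substrate and the stereochemistry. A8 is a (Z)-enedione whose geometry is labile (the E isomer cannot cyclise) and which is itself a strong acceptor likely to oligomerise under the condensation conditions. The 7-endo closure must outrun intermolecular addition, and A7 is racemic unless a catalyst-controlled cascade is invented for this ring size. The chosen plan sets against this an absolute configuration from an established catalytic Michael addition and an auxiliary aldol, and a ring closure whose regiochemistry cannot be ambiguous.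

Key step: step 13

Assumption 1: in step 3 the (E)-silyl ketene acetal 6 is taken to give the syn methyl/aryl adduct and the (S,S)-ligand to expose the Si face of 3, by analogy with related bis(oxazoline)–copper Michael additions of propionate thioester enol silanes; if either sense is the reverse, the (Z)-isomer of 6 (enolisation without DMPU) or the (R,R)-ligand is used.

Assumption 2: lactol 26 and its ring-opened keto acid are ring–chain tautomers and are treated as one compound, written in the bridged form.

## Steps

Step 1
Reactants: 1 3,4,5-trimethoxybenzaldehyde; 2 dimethyl malonate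
Product: 3 dimethyl 2-[(3,4,5-trimethoxyphenyl)methylidene]propanedioate
Conditions: piperidine (cat.), AcOH (cat.), toluene, reflux, Dean–Stark
Reagents that add atoms: none
Why: Knoevenagel condensation driven by azeotropic removal of water; no stereocenter is formed.

Step 2
Reactants: 4 S-tert-butyl propanethioate
Product: 6 (1E)-1-(tert-butylsulfanyl)-1-[(trimethylsilyl)oxy]prop-1-ene, via lithium enolate 5 (not isolated)
Conditions: LiN(iPr)2, THF/DMPU, −78 °C; Me3SiCl, −78 °C → rt
Reagents that add atoms: chlorotrimethylsilane, C[Si](C)(C)Cl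
Why: Kinetic enolisation of the thioester in the presence of DMPU favours the enolate with methyl cis to oxygen (5), and O-silylation fixes that geometry as the (E)-silyl ketene acetal; this is the standard preparation of such enol silanes.

Step 3
Reactants: 3 dimethyl 2-[(3,4,5-trimethoxyphenyl)methylidene]propanedioate; 6 (1E)-1-(tert-butylsulfanyl)-1-[(trimethylsilyl)oxy]prop-1-ene
Product: 7 dimethyl 2-[(1S,2R)-3-(tert-butylsulfanyl)-2-methyl-3-oxo-1-(3,4,5-trimethoxyphenyl)propyl]propanedioate
Conditions: [Cu((S,S)-t-Bu-box)](SbF6)2 (10 mol %; t-Bu-box = 2,2'-(propane-2,2-diyl)bis(4-tert-butyl-4,5-dihydro-1,3-oxazole)), (CF3)2CHOH (2 equiv), toluene/CH2Cl2 3:1, −78 °C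
Reagents that add atoms: none
Why: Mukaiyama–Michael addition under a divalent copper bis(oxazoline) Lewis acid: the malonate chelates copper and the ligand tert-butyl groups block one face of the β-carbon, so 6 should add to the open Si face and set the aryl-bearing carbon (S). The (E) geometry of 6 is relied on for the syn methyl/aryl relationship (2R), and the fluorinated alcohol takes the silyl group and turns the catalyst over.

Step 4
Reactants: 7 dimethyl 2-[(1S,2R)-3-(tert-butylsulfanyl)-2-methyl-3-oxo-1-(3,4,5-trimethoxyphenyl)propyl]propanedioate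
Product: 8 methyl (3S,4R)-5-(tert-butylsulfanyl)-4-methyl-5-oxo-3-(3,4,5-trimethoxyphenyl)pentanoate
Conditions: LiCl (2 equiv), H2O (2 equiv), DMSO, 150 °C
Reagents that add atoms: none
Why: Krapcho dealkoxycarbonylation: chloride demethylates one malonate ester, the carboxylate loses CO2 and water protonates the ester enolate; the near-neutral medium should leave the thioester and its α-stereocenter untouched.

Step 5
Reactants: 8 methyl (3S,4R)-5-(tert-butylsulfanyl)-4-methyl-5-oxo-3-(3,4,5-trimethoxyphenyl)pentanoate
Product: 9 (3S,4R)-5-(tert-butylsulfanyl)-4-methyl-5-oxo-3-(3,4,5-trimethoxyphenyl)pentanoic acid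
Conditions: LiI (5 equiv), EtOAc, reflux; then 1 M HCl
Reagents that add atoms: none
Why: Lithium-assisted SN2 demethylation of the methyl ester by iodide; the S-tert-butyl thioester has no primary alkyl–oxygen bond to attack, so only the acetate arm is unmasked, and no hydroxide is present to hydrolyse the thioester or epimerise its α-carbon.

Step 6
Reactants: 9 (3S,4R)-5-(tert-butylsulfanyl)-4-methyl-5-oxo-3-(3,4,5-trimethoxyphenyl)pentanoic acid; 10 (4R)-4-benzyl-1,3-oxazolidin-2-one
Product: 12 S-tert-butyl (2R,3S)-5-[(4R)-4-benzyl-2-oxo-1,3-oxazolidin-3-yl]-2-methyl-5-oxo-3-(3,4,5-trimethoxyphenyl)pentanethioate, via mixed pivalic anhydride 11 (not isolated)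
Conditions: t-BuCOCl, Et3N, THF, −20 °C; then 10, LiCl, −20 °C → rt
Reagents that add atoms: none
Why: N-acylation of the oxazolidinone through the mixed pivalic anhydride with LiCl/Et3N activation; the thioester is not activated under these conditions and no stereocenter is touched.

Step 7
Reactants: 13 prop-2-yn-1-ol; 14 allylmagnesium bromide
Product: 16 (2Z)-2-(iodomethylidene)pent-4-en-1-ol, via alkenylmagnesium chelate 15 (not isolated)
Conditions: 14 (2.5 equiv), Et2O, 0 °C → rt; then I2, THF, −78 → 0 °C
Reagents that add atoms: iodine, II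
Why: Alkoxide-directed anti-carbomagnesiation of the propargylic alcohol: allyl adds to the internal carbon and magnesium to the terminal carbon, held cis to CH2O in chelate 15, and iodinolysis with retention gives the Z iodide.

Step 8
Reactants: 16 (2Z)-2-(iodomethylidene)pent-4-en-1-ol
Product: 17 (2Z)-2-(iodomethylidene)pent-4-enal
Conditions: Dess–Martin periodinane, CH2Cl2, 0 °C; used without storage
Reagents that add atoms: none
Why: Dess–Martin oxidation of the primary allylic alcohol under non-basic, non-nucleophilic conditions that should not isomerise the β-iodo enal.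

Step 9
Reactants: 12 S-tert-butyl (2R,3S)-5-[(4R)-4-benzyl-2-oxo-1,3-oxazolidin-3-yl]-2-methyl-5-oxo-3-(3,4,5-trimethoxyphenyl)pentanethioate; 17 (2Z)-2-(iodomethylidene)pent-4-enal
Product: 20 S-tert-butyl (2R,3S,4R,5R,6Z)-4-{[(4R)-4-benzyl-2-oxo-1,3-oxazolidin-3-yl]carbonyl}-5-hydroxy-6-(iodomethylidene)-2-methyl-3-(3,4,5-trimethoxyphenyl)non-8-enethioate, via boron enolate 18 (not isolated), via boron aldolate 19 (not isolated)
Conditions: Bu2BOTf, iPr2NEt, CH2Cl2, 0 °C; 17, −78 → 0 °C; then pH 7 buffer, MeOH, 30% H2O2, 0 °C
Reagents that add atoms: none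
Why: Evans syn-aldol: soft enolisation acts only on the imide arm (the α-branched thioester is not enolised) and gives the Z boron enolate, which reacts through a closed Zimmerman–Traxler transition state on the face away from the benzyl group. The (4R) auxiliary should set C4 (R, the future bridgehead) and the carbinol C5 (R) and override the resident stereocenters.

Step 10
Reactants: 20 S-tert-butyl (2R,3S,4R,5R,6Z)-4-{[(4R)-4-benzyl-2-oxo-1,3-oxazolidin-3-yl]carbonyl}-5-hydroxy-6-(iodomethylidene)-2-methyl-3-(3,4,5-trimethoxyphenyl)non-8-enethioate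
Product: 21 S-tert-butyl (2R,3S,4R,5R,6Z)-4-{[(4R)-4-benzyl-2-oxo-1,3-oxazolidin-3-yl]carbonyl}-5-{[tert-butyl(dimethyl)silyl]oxy}-6-(iodomethylidene)-2-methyl-3-(3,4,5-trimethoxyphenyl)non-8-enethioate
Conditions: t-BuMe2SiOTf, 2,6-lutidine, CH2Cl2, −78 → 0 °C
Reagents that add atoms: tert-butyldimethylsilyl trifluoromethanesulfonate, CC(C)(C)[Si](C)(C)OS(=O)(=O)C(F)(F)F
Why: Silylation of a hindered secondary allylic alcohol with the silyl triflate; prompt protection blocks retro-aldol cleavage and δ-lactonisation of the hydroxyl onto the thioester.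

Step 11
Reactants: 21 S-tert-butyl (2R,3S,4R,5R,6Z)-4-{[(4R)-4-benzyl-2-oxo-1,3-oxazolidin-3-yl]carbonyl}-5-{[tert-butyl(dimethyl)silyl]oxy}-6-(iodomethylidene)-2-methyl-3-(3,4,5-trimethoxyphenyl)non-8-enethioate
Product: 22 (2R,3R,4R)-2-[(1R,2Z)-1-{[tert-butyl(dimethyl)silyl]oxy}-2-(iodomethylidene)pent-4-en-1-yl]-4-methyl-3-(3,4,5-trimethoxyphenyl)pentanedioic acid
Conditions: LiOH, 30% H2O2, THF/H2O, 0 °C → rt; Na2SO3; then 1 M HCl to pH 3
Reagents that add atoms: lithium hydroperoxide (from LiOH and H2O2), [Li+].[O-]O
Why: Hydroperoxide attacks the exocyclic imide carbonyl selectively (standard auxiliary removal) and perhydrolyses the thioester, and sulfite reduces the peroxy acids; the silyl ether prevents retro-aldol and no stereocenter is involved.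

Step 12
Reactants: 22 (2R,3R,4R)-2-[(1R,2Z)-1-{[tert-butyl(dimethyl)silyl]oxy}-2-(iodomethylidene)pent-4-en-1-yl]-4-methyl-3-(3,4,5-trimethoxyphenyl)pentanedioic acid
Product: 23 (3R,4R,5R)-3-[(1R,2Z)-1-{[tert-butyl(dimethyl)silyl]oxy}-2-(iodomethylidene)pent-4-en-1-yl]-5-methyl-4-(3,4,5-trimethoxyphenyl)oxane-2,6-dione
Conditions: N,N'-dicyclohexylcarbodiimide (1.05 equiv), CH2Cl2, 0 °C → rt; filter
Reagents that add atoms: none
Why: Carbodiimide dehydration of a glutaric acid to its six-membered cyclic anhydride; the cold, neutral conditions should preserve the silyl ether and both α-stereocenters (3,4-trans, 4,5-trans).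

Step 13
Reactants: 23 (3R,4R,5R)-3-[(1R,2Z)-1-{[tert-butyl(dimethyl)silyl]oxy}-2-(iodomethylidene)pent-4-en-1-yl]-5-methyl-4-(3,4,5-trimethoxyphenyl)oxane-2,6-dione
Product: 26 (1R,2R,5S,8R,9R)-2-{[tert-butyl(dimethyl)silyl]oxy}-5-hydroxy-9-methyl-3-(prop-2-en-1-yl)-8-(3,4,5-trimethoxyphenyl)-6-oxabicyclo[3.2.2]non-3-en-7-one, via alkenylchromium 24 (not isolated), via chromium lactolate 25 (not isolated)
Conditions: CrCl2 (6 equiv), NiCl2 (2 mol %), dry degassed DMF, 0.005 M, rt; then H2O
Reagents that add atoms: none
Why: Proposed new method: zerovalent nickel, formed from NiCl2 by CrCl2, inserts into the alkenyl C–I bond of 23 and passes the alkenyl group to trivalent chromium with retention of the Z geometry (24); the alkenyl carbon then adds to the distal anhydride carbonyl and the chromium lactolate 25 is protonated on work-up. The closest known reaction types are the intramolecular Nozaki–Hiyama–Kishi addition of alkenyl iodides to aldehydes and the mono-addition of alkenyl metal reagents to cyclic anhydrides; an anhydride carbonyl is more electrophilic than the ketones that alkenylchromium reagents tolerate and is held within reach here, so addition is expected but has not been shown for this electrophile class. The seven-membered carbocycle closes in the 7-exo-trig mode (the attacked C=O is exocyclic to the new ring), and the six-membered lactol ring of the bicycle is the former anhydride ring. The step needs regioselectivity between the two anhydride carbonyls, and the tether secures it: from the ring carbon that carries the side chain, the near carbonyl could only give a four-membered ring. The new lactol stereocenter (5S) is fixed by the bridge, because the alkenyl carbon can reach the carbonyl only from the ring face that carries the side chain, which leaves the hydroxyl exo. The Z geometry from step 7 is what puts the metal-bearing carbon on the same side as the ring. High dilution and dry solvent guard against intermolecular addition and protonation of 24.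

Step 14
Reactants: 26 (1R,2R,5S,8R,9R)-2-{[tert-butyl(dimethyl)silyl]oxy}-5-hydroxy-9-methyl-3-(prop-2-en-1-yl)-8-(3,4,5-trimethoxyphenyl)-6-oxabicyclo[3.2.2]non-3-en-7-one
Product: 27 (1R,2R,5S,8R,9R)-2-hydroxy-5-methoxy-9-methyl-3-(prop-2-en-1-yl)-8-(3,4,5-trimethoxyphenyl)-6-oxabicyclo[3.2.2]non-3-en-7-one
Conditions: HCl (0.5 M in MeOH), 0 °C → rt
Reagents that add atoms: methanol, CO
Why: Acid-catalysed exchange at the lactol carbon through the bridged oxocarbenium ion should give the methyl pseudo-ester, the usual outcome for pseudo-acids in acidic methanol, and the same acid cleaves the silyl ether; the ketal configuration is fixed by the bicycle.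

Step 15
Reactants: 27 (1R,2R,5S,8R,9R)-2-hydroxy-5-methoxy-9-methyl-3-(prop-2-en-1-yl)-8-(3,4,5-trimethoxyphenyl)-6-oxabicyclo[3.2.2]non-3-en-7-one
Product: 28 (1R,5S,8R,9R)-5-methoxy-9-methyl-3-(prop-2-en-1-yl)-8-(3,4,5-trimethoxyphenyl)-6-oxabicyclo[3.2.2]non-3-ene-2,7-dione
Conditions: Dess–Martin periodinane, CH2Cl2, rt
Reagents that add atoms: none
Why: Dess–Martin oxidation of the secondary allylic alcohol to the enone; the bridgehead carbon between ketone and lactone cannot enolise (Bredt's rule), so its configuration is safe.

## Compound list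

1 | 3,4,5-trimethoxybenzaldehyde | COc1cc(C=O)cc(OC)c1OC | starting material
2 | dimethyl malonate | COC(=O)CC(=O)OC | starting material
3 | dimethyl 2-[(3,4,5-trimethoxyphenyl)methylidene]propanedioate | COC(=O)C(=Cc1cc(OC)c(OC)c(OC)c1)C(=O)OC | intermediate
4 | S-tert-butyl propanethioate | CCC(=O)SC(C)(C)C | starting material
5 | lithium (1E)-1-(tert-butylsulfanyl)prop-1-en-1-olate | C/C=C(\[O-])SC(C)(C)C.[Li+] | intermediate
6 | (1E)-1-(tert-butylsulfanyl)-1-[(trimethylsilyl)oxy]prop-1-ene | C/C=C(\O[Si](C)(C)C)SC(C)(C)C | intermediate
7 | dimethyl 2-[(1S,2R)-3-(tert-butylsulfanyl)-2-methyl-3-oxo-1-(3,4,5-trimethoxyphenyl)propyl]propanedioate | COC(=O)C(C(=O)OC)[C@H](c1cc(OC)c(OC)c(OC)c1)[C@H](C(=O)SC(C)(C)C)C | intermediate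
8 | methyl (3S,4R)-5-(tert-butylsulfanyl)-4-methyl-5-oxo-3-(3,4,5-trimethoxyphenyl)pentanoate | COC(=O)C[C@H](c1cc(OC)c(OC)c(OC)c1)[C@H](C(=O)SC(C)(C)C)C | intermediate
9 | (3S,4R)-5-(tert-butylsulfanyl)-4-methyl-5-oxo-3-(3,4,5-trimethoxyphenyl)pentanoic acid | OC(=O)C[C@H](c1cc(OC)c(OC)c(OC)c1)[C@H](C(=O)SC(C)(C)C)C | intermediate
10 | (4R)-4-benzyl-1,3-oxazolidin-2-one | O=C1N[C@H](Cc2ccccc2)CO1 | starting material
11 | 2,2-dimethylpropanoic (3S,4R)-5-(tert-butylsulfanyl)-4-methyl-5-oxo-3-(3,4,5-trimethoxyphenyl)pentanoic anhydride | CC(C)(C)C(=O)OC(=O)C[C@H](c1cc(OC)c(OC)c(OC)c1)[C@H](C(=O)SC(C)(C)C)C | intermediate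
12 | S-tert-butyl (2R,3S)-5-[(4R)-4-benzyl-2-oxo-1,3-oxazolidin-3-yl]-2-methyl-5-oxo-3-(3,4,5-trimethoxyphenyl)pentanethioate | O=C1OC[C@@H](Cc2ccccc2)N1C(=O)C[C@H](c1cc(OC)c(OC)c(OC)c1)[C@H](C(=O)SC(C)(C)C)C | intermediate
13 | prop-2-yn-1-ol | C#CCO | starting material
14 | allylmagnesium bromide (CH2=CHCH2MgBr) | C=CC[Mg]Br | starting material
15 | bromomagnesium (2Z)-2-[(bromomagnesio)methylidene]pent-4-en-1-olate | C=CC/C(CO[Mg]Br)=C/[Mg]Br | intermediate
16 | (2Z)-2-(iodomethylidene)pent-4-en-1-ol | OC/C(CC=C)=C\I | intermediate
17 | (2Z)-2-(iodomethylidene)pent-4-enal | O=C/C(CC=C)=C\I | intermediate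
18 | S-tert-butyl (2R,3S,4Z)-5-[(4R)-4-benzyl-2-oxo-1,3-oxazolidin-3-yl]-5-[(dibutylboranyl)oxy]-2-methyl-3-(3,4,5-trimethoxyphenyl)pent-4-enethioate | CCCCB(CCCC)O/C(=C\[C@H](c1cc(OC)c(OC)c(OC)c1)[C@H](C(=O)SC(C)(C)C)C)N1[C@H](Cc2ccccc2)COC1=O | intermediate
19 | S-tert-butyl (2R,3S,4R,5R,6Z)-4-{[(4R)-4-benzyl-2-oxo-1,3-oxazolidin-3-yl]carbonyl}-5-[(dibutylboranyl)oxy]-6-(iodomethylidene)-2-methyl-3-(3,4,5-trimethoxyphenyl)non-8-enethioate | O=C1OC[C@@H](Cc2ccccc2)N1C(=O)[C@@H]([C@@H](OB(CCCC)CCCC)/C(CC=C)=C\I)[C@H](c1cc(OC)c(OC)c(OC)c1)[C@H](C(=O)SC(C)(C)C)C | intermediate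
20 | S-tert-butyl (2R,3S,4R,5R,6Z)-4-{[(4R)-4-benzyl-2-oxo-1,3-oxazolidin-3-yl]carbonyl}-5-hydroxy-6-(iodomethylidene)-2-methyl-3-(3,4,5-trimethoxyphenyl)non-8-enethioate | O=C1OC[C@@H](Cc2ccccc2)N1C(=O)[C@@H]([C@@H](O)/C(CC=C)=C\I)[C@H](c1cc(OC)c(OC)c(OC)c1)[C@H](C(=O)SC(C)(C)C)C | intermediate
21 | S-tert-butyl (2R,3S,4R,5R,6Z)-4-{[(4R)-4-benzyl-2-oxo-1,3-oxazolidin-3-yl]carbonyl}-5-{[tert-butyl(dimethyl)silyl]oxy}-6-(iodomethylidene)-2-methyl-3-(3,4,5-trimethoxyphenyl)non-8-enethioate | O=C1OC[C@@H](Cc2ccccc2)N1C(=O)[C@@H]([C@@H](O[Si](C)(C)C(C)(C)C)/C(CC=C)=C\I)[C@H](c1cc(OC)c(OC)c(OC)c1)[C@H](C(=O)SC(C)(C)C)C | intermediate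
22 | (2R,3R,4R)-2-[(1R,2Z)-1-{[tert-butyl(dimethyl)silyl]oxy}-2-(iodomethylidene)pent-4-en-1-yl]-4-methyl-3-(3,4,5-trimethoxyphenyl)pentanedioic acid | OC(=O)[C@@H]([C@@H](O[Si](C)(C)C(C)(C)C)/C(CC=C)=C\I)[C@H](c1cc(OC)c(OC)c(OC)c1)[C@H](C(=O)O)C | intermediate
23 | (3R,4R,5R)-3-[(1R,2Z)-1-{[tert-butyl(dimethyl)silyl]oxy}-2-(iodomethylidene)pent-4-en-1-yl]-5-methyl-4-(3,4,5-trimethoxyphenyl)oxane-2,6-dione (3,4-trans, 4,5-trans) | O=C1OC(=O)[C@@H]([C@@H](O[Si](C)(C)C(C)(C)C)/C(CC=C)=C\I)[C@H](c2cc(OC)c(OC)c(OC)c2)[C@H]1C | intermediate
24 | (3R,4R,5R)-3-[(1R,2Z)-1-{[tert-butyl(dimethyl)silyl]oxy}-2-[(dichlorochromio)methylidene]pent-4-en-1-yl]-5-methyl-4-(3,4,5-trimethoxyphenyl)oxane-2,6-dione | O=C1OC(=O)[C@@H]([C@@H](O[Si](C)(C)C(C)(C)C)/C(CC=C)=C\[Cr](Cl)Cl)[C@H](c2cc(OC)c(OC)c(OC)c2)[C@H]1C | intermediate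
25 | dichlorochromium alkoxide of lactol 26: (1R,2R,5R,8R,9R)-2-{[tert-butyl(dimethyl)silyl]oxy}-9-methyl-7-oxo-3-(prop-2-en-1-yl)-8-(3,4,5-trimethoxyphenyl)-6-oxabicyclo[3.2.2]non-3-en-5-olate (same spatial arrangement as 26; the C5 descriptor changes because O–Cr outranks O6) | C=CCC1=C[C@@]2(O[Cr](Cl)Cl)OC(=O)[C@@H]([C@H]1O[Si](C)(C)C(C)(C)C)[C@H](c1cc(OC)c(OC)c(OC)c1)[C@H]2C | intermediate
26 | (1R,2R,5S,8R,9R)-2-{[tert-butyl(dimethyl)silyl]oxy}-5-hydroxy-9-methyl-3-(prop-2-en-1-yl)-8-(3,4,5-trimethoxyphenyl)-6-oxabicyclo[3.2.2]non-3-en-7-one | C=CCC1=C[C@@]2(O)OC(=O)[C@@H]([C@H]1O[Si](C)(C)C(C)(C)C)[C@H](c1cc(OC)c(OC)c(OC)c1)[C@H]2C | intermediate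
27 | (1R,2R,5S,8R,9R)-2-hydroxy-5-methoxy-9-methyl-3-(prop-2-en-1-yl)-8-(3,4,5-trimethoxyphenyl)-6-oxabicyclo[3.2.2]non-3-en-7-one | C=CCC1=C[C@@]2(OC)OC(=O)[C@@H]([C@H]1O)[C@H](c1cc(OC)c(OC)c(OC)c1)[C@H]2C | intermediate
28 | (1R,5S,8R,9R)-5-methoxy-9-methyl-3-(prop-2-en-1-yl)-8-(3,4,5-trimethoxyphenyl)-6-oxabicyclo[3.2.2]non-3-ene-2,7-dione | C=CCC1=C[C@@]2(OC)OC(=O)[C@@H](C1=O)[C@H](c1cc(OC)c(OC)c(OC)c1)[C@H]2C | target

## Step count and risks

Total: 15 steps. Longest linear sequence: 12 steps (steps 1, 3, 4, 5, 6, 9, 10, 11, 12, 13, 14, 15, from aldehyde 1).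

**Step 13 (key step, proposed new method).** The most likely failure is protonation of the alkenylchromium before it adds, because an anhydride carbonyl is a slower partner than an aldehyde, together with slow consumption of the anhydride by the Lewis-acidic chromium salts and adventitious water. The fallback uses known chemistry and sets out from 23. N,O-Dimethylhydroxylamine opens the anhydride at the less hindered carbonyl (the one next to the methyl-bearing carbon) to give the Weinreb amide acid F1. After deprotonation of the acid with NaH, iodine–lithium exchange with t-BuLi at −90 °C triggers a Parham-type intramolecular acylation of the amide and gives the cycloheptenone acid F2. Acidic methanol as in step 14 then converts F2 into the pseudo-ester, and the route is rejoined at 27.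

**Step 3.** The most likely failure is poor or reversed simple diastereoselection at the methyl-bearing carbon, since the open transition state is only weakly biased by the enol silane geometry. The fallback sets out from 7, obtained as a mixture at that center. Hydroxide hydrolysis followed by acidification and heating gives the diacid F3, and hot acetic anhydride with a trace of Et3N closes and equilibrates it to the trans anhydride F4. The lithium salt of 10 (from n-BuLi) opens F4 at the less hindered carbonyl to give the imide acid F5. Steglich thioesterification of F5 with 2-methylpropane-2-thiol, DCC and 4-(dimethylamino)pyridine rejoins the route at 12.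

**Step 5.** The most likely failure is erosion of the configuration α to the thioester during prolonged heating, or sluggish demethylation that forces harsher conditions. The fallback sets out from 1 and 6 and avoids methyl esters. Knoevenagel condensation of 1 with diallyl malonate gives the diallyl arylidene malonate F6, and the copper-catalysed addition of 6 as in step 3 gives the diallyl adduct F7. Deallylation with Pd(PPh3)4 and morpholine at room temperature, then decarboxylation of the malonic acid on warming in toluene, rejoins the route at 9 without a separate Krapcho step.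

**Step 9.** The most likely failure is geometric isomerisation of the β-iodo enal, or addition–elimination at its iodine-bearing carbon by the amine base, either before or during the aldol; a sluggish reaction of the hindered enolate would make this worse. The fallback sets out from the alkenylmagnesium chelate 15 (from 13 and 14) and introduces iodine late. Quenching 15 with Bu3SnCl gives the stannyl alcohol F8, and Dess–Martin oxidation gives the stannyl enal F9. The same boron aldol with 12 gives the stannyl aldol F10. Iododestannylation of F10 with I2 in CH2Cl2 at 0 °C, with retention of geometry, rejoins the route at 20.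

**Step 11.** The most likely failure is incomplete perhydrolysis of the hindered S-tert-butyl thioester while the imide is cleaved cleanly. The fallback sets out from 21 and accepts this outcome. The mono-acid thioester F11 is isolated and closed directly by thiophilic activation with AgO2CCF3 and Na2HPO4 in CH2Cl2; the carboxylate attacks the silver-activated thioester and the route is rejoined at 23.

**Step 14.** The most likely failure is ring opening to the normal methyl ester of the keto acid, or ionisation of the allylic C2 carbinol under acid with solvolysis or transposition. The fallback sets out from 26 and changes the order of events. HF·pyridine in THF removes the silyl group to give the lactol diol F12, and Dess–Martin oxidation gives the keto lactol F13, in which C2 can no longer ionise. Mild ketalisation with pyridinium p-toluenesulfonate, MeOH and HC(OMe)3 then gives the target, rejoining at 28.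

## Further compounds

F1 | step 13 | (2R,3R,4R)-2-[(1R,2Z)-1-{[tert-butyl(dimethyl)silyl]oxy}-2-(iodomethylidene)pent-4-en-1-yl]-5-[methoxy(methyl)amino]-4-methyl-5-oxo-3-(3,4,5-trimethoxyphenyl)pentanoic acid | OC(=O)[C@@H]([C@@H](O[Si](C)(C)C(C)(C)C)/C(CC=C)=C\I)[C@H](c1cc(OC)c(OC)c(OC)c1)[C@H](C(=O)N(C)OC)C
F2 | step 13 | (1R,2R,6R,7R)-2-{[tert-butyl(dimethyl)silyl]oxy}-6-methyl-5-oxo-3-(prop-2-en-1-yl)-7-(3,4,5-trimethoxyphenyl)cyclohept-3-ene-1-carboxylic acid | OC(=O)[C@H]1[C@@H](O[Si](C)(C)C(C)(C)C)C(CC=C)=CC(=O)[C@H](C)[C@H]1c2cc(OC)c(OC)c(OC)c2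
F3 | step 3 | (2R,3S)-2-methyl-3-(3,4,5-trimethoxyphenyl)pentanedioic acid | OC(=O)C[C@H](c1cc(OC)c(OC)c(OC)c1)[C@H](C(=O)O)C
F4 | step 3 | (3R,4S)-3-methyl-4-(3,4,5-trimethoxyphenyl)oxane-2,6-dione (trans) | O=C1OC(=O)C[C@H](c2cc(OC)c(OC)c(OC)c2)[C@H]1C
F5 | step 3 | (2R,3S)-5-[(4R)-4-benzyl-2-oxo-1,3-oxazolidin-3-yl]-2-methyl-5-oxo-3-(3,4,5-trimethoxyphenyl)pentanoic acid | O=C1OC[C@@H](Cc2ccccc2)N1C(=O)C[C@H](c1cc(OC)c(OC)c(OC)c1)[C@H](C(=O)O)C
F6 | step 5 | bis(prop-2-en-1-yl) 2-[(3,4,5-trimethoxyphenyl)methylidene]propanedioate | C=CCOC(=O)C(=Cc1cc(OC)c(OC)c(OC)c1)C(=O)OCC=C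
F7 | step 5 | bis(prop-2-en-1-yl) 2-[(1S,2R)-3-(tert-butylsulfanyl)-2-methyl-3-oxo-1-(3,4,5-trimethoxyphenyl)propyl]propanedioate | C=CCOC(=O)C(C(=O)OCC=C)[C@H](c1cc(OC)c(OC)c(OC)c1)[C@H](C(=O)SC(C)(C)C)C
F8 | step 9 | (2Z)-2-[(tributylstannyl)methylidene]pent-4-en-1-ol | OC/C(CC=C)=C\[Sn](CCCC)(CCCC)CCCC
F9 | step 9 | (2Z)-2-[(tributylstannyl)methylidene]pent-4-enal | O=C/C(CC=C)=C\[Sn](CCCC)(CCCC)CCCC
F10 | step 9 | S-tert-butyl (2R,3S,4R,5R,6Z)-4-{[(4R)-4-benzyl-2-oxo-1,3-oxazolidin-3-yl]carbonyl}-5-hydroxy-2-methyl-6-[(tributylstannyl)methylidene]-3-(3,4,5-trimethoxyphenyl)non-8-enethioate | O=C1OC[C@@H](Cc2ccccc2)N1C(=O)[C@@H]([C@@H](O)/C(CC=C)=C\[Sn](CCCC)(CCCC)CCCC)[C@H](c1cc(OC)c(OC)c(OC)c1)[C@H](C(=O)SC(C)(C)C)C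
F11 | step 11 | (2R,3S,4R)-5-(tert-butylsulfanyl)-2-[(1R,2Z)-1-{[tert-butyl(dimethyl)silyl]oxy}-2-(iodomethylidene)pent-4-en-1-yl]-4-methyl-5-oxo-3-(3,4,5-trimethoxyphenyl)pentanoic acid | OC(=O)[C@@H]([C@@H](O[Si](C)(C)C(C)(C)C)/C(CC=C)=C\I)[C@H](c1cc(OC)c(OC)c(OC)c1)[C@H](C(=O)SC(C)(C)C)C
F12 | step 14 | (1R,2R,5S,8R,9R)-2,5-dihydroxy-9-methyl-3-(prop-2-en-1-yl)-8-(3,4,5-trimethoxyphenyl)-6-oxabicyclo[3.2.2]non-3-en-7-one | C=CCC1=C[C@@]2(O)OC(=O)[C@@H]([C@H]1O)[C@H](c1cc(OC)c(OC)c(OC)c1)[C@H]2C
F13 | step 14 | (1R,5S,8R,9R)-5-hydroxy-9-methyl-3-(prop-2-en-1-yl)-8-(3,4,5-trimethoxyphenyl)-6-oxabicyclo[3.2.2]non-3-ene-2,7-dione | C=CCC1=C[C@@]2(O)OC(=O)[C@@H](C1=O)[C@H](c1cc(OC)c(OC)c(OC)c1)[C@H]2C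
A1 | alternative 1 | methyl 10-methoxy-3,3,9-trimethyl-1,5-dioxaspiro[5.6]dodeca-7,9,11-triene-7-carboxylate | COC(=O)C1=CC(C)=C(OC)C=CC12OCC(C)(C)CO2
A2 | alternative 1 | methyl 6-methoxy-5-methyl-2-oxo-2H-pyran-3-carboxylate | COC(=O)C1=CC(C)=C(OC)OC1=O
A3 | alternative 1 | 6,6-dimethyl-4,8-dioxaspiro[2.5]oct-1-ene | CC1(C)COC2(C=C2)OC1
A4 | alternative 2 | (3R,4R,5R)-3-[(1S,2Z)-1-hydroxy-2-(iodomethylidene)pent-4-en-1-yl]-5-methyl-4-(3,4,5-trimethoxyphenyl)oxan-2-one | O=C1OC[C@H](C)[C@@H](c2cc(OC)c(OC)c(OC)c2)[C@@H]1[C@H](O)/C(CC=C)=C\I
A5 | alternative 2 | (5R)-5-methyl-5,6-dihydro-2H-pyran-2-one | O=C1OC[C@H](C)C=C1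
A6 | alternative 2 | (3,4,5-trimethoxyphenyl)magnesium bromide | COc1cc([Mg]Br)cc(OC)c1OC
A7 | alternative 3 | tert-butyl (1R,6R,7R)-6-methyl-2,5-dioxo-3-(prop-2-en-1-yl)-7-(3,4,5-trimethoxyphenyl)cyclohept-3-ene-1-carboxylate | C=CCC1=CC(=O)[C@H](C)[C@@H](c2cc(OC)c(OC)c(OC)c2)[C@@H](C(=O)OC(C)(C)C)C1=O
A8 | alternative 3 | tert-butyl (4Z)-3,6-dioxo-4-(prop-2-en-1-yl)oct-4-enoate | CCC(=O)/C=C(CC=C)\C(=O)CC(=O)OC(C)(C)C
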